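Ring A is disconnected at the C8–C8a bond. The benzene ring that carries four adjacent oxygens (C5–C8) and is fused to pyranone ring C at C4a–C8a is traced back to a squarate-derived cyclobutenone attached through its C4 to pyranone C3 (the future C4a). Heating opens the four-membered ring to a dienylketene that closes onto the pyranone C2–H, so ring A forms in one operation with every oxygen already differentiated (5-OMe, 6-OMe, 7-OtBu, 8-OH). The precursor is a 4-(6-aryl-5-methoxy-4-oxopyran-3-yl)-2-tert-butoxy-3,4-dimethoxycyclobutenone; its oxygen order comes from addition of the pyranonyl Grignard reagent to symmetrical di-tert-butyl squarate and exchange of only the vinylogous-ester tert-butyl group for methyl.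

Key step: step 9

Remark: the ring expansion maps cyclobutenone C1, C2, C3, C4 onto chromone C8, C7, C6, C5, so the precursor must be the 2-tert-butoxy-3,4-dimethoxy isomer, and the carbon that closes ring A is C2–H of the pyran-3-yl unit (the CH next to the ring oxygen).
Remark: the target is achiral; every intermediate with a stereocentre (6, 7, 12–15, 17) is racemic or a diastereomer mixture and its stereocentre is erased later.
Remark: 3,4-dibromofuran and di-tert-butyl squarate are taken as purchased; Ar = 2,4-bis(benzyloxy)-5-methoxyphenyl.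

Step 1
Reactants: 1 2,4,5-trimethoxybenzaldehyde
Product: 2 2,4-dihydroxy-5-methoxybenzaldehyde
Conditions: AlCl3 (5 equiv), CH2Cl2, 0 °C → rt; aq. HCl
Reagents that add atoms: none
Why: Lewis-acid aryl methyl ether cleavage should be selective for the methoxy groups ortho (chelation to the formyl oxygen) and para (conjugated with the complexed carbonyl) to the aldehyde, so the meta 5-methoxy group is kept.

Step 2
Reactants: 2 2,4-dihydroxy-5-methoxybenzaldehyde
Product: 3 2,4-bis(benzyloxy)-5-methoxybenzaldehyde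
Conditions: BnBr (2.5 equiv), K2CO3, DMF, 60 °C
Reagents that add atoms: benzyl bromide, BrCc1ccccc1
Why: Williamson ether synthesis, in which warm DMF and excess halide also alkylate the hydrogen-bonded 2-hydroxyl.

Step 3
Reactants: 4 3,4-dibromofuran; 3 2,4-bis(benzyloxy)-5-methoxybenzaldehyde
Product: 6 rac-[2,4-bis(benzyloxy)-5-methoxyphenyl](3,4-dibromofuran-2-yl)methanol, via (3,4-dibromofuran-2-yl)lithium 5 (not isolated)
Conditions: LDA, THF, −78 °C; then 3, −78 °C; aq. NH4Cl
Reagents that add atoms: none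
Why: Amide-base deprotonation of the dibromofuran occurs at one of its two equivalent α-positions without halogen migration at −78 °C, and 1,2-addition of the furyllithium to the aldehyde gives the racemic carbinol, whose stereocentre disappears in step 4.

Step 4
Reactants: 6 rac-[2,4-bis(benzyloxy)-5-methoxyphenyl](3,4-dibromofuran-2-yl)methanol
Product: 8 2-[2,4-bis(benzyloxy)-5-methoxyphenyl]-5-bromo-3-hydroxy-4H-pyran-4-one, via 4,5-dibromo-6-hydroxy-2H-pyran-3(6H)-one hemiacetal 7 (not isolated)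
Conditions: VO(acac)2 (5 mol %), t-BuOOH, CH2Cl2, 0 °C → rt; then TFA, THF–H2O, 50 °C
Reagents that add atoms: tert-butyl hydroperoxide, CC(C)(C)OO; water, O
Why: Hydroxyl-directed vanadium-catalysed Achmatowicz oxidative ring expansion should give hemiacetal 7 without an electrophilic halogen that would attack the electron-rich arene, and acid then effects the maltol-type aromatisation (enolisation at C2, loss of the C6 hydroxyl, attack of water at C4, loss of HBr), which turns the C4 bromine into the carbonyl oxygen and keeps the C5 bromine exactly where the metal is needed.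

Step 5
Reactants: 8 2-[2,4-bis(benzyloxy)-5-methoxyphenyl]-5-bromo-3-hydroxy-4H-pyran-4-one
Product: 9 2-[2,4-bis(benzyloxy)-5-methoxyphenyl]-5-bromo-3-methoxy-4H-pyran-4-one
Conditions: MeI, K2CO3, DMF, rt
Reagents that add atoms: iodomethane, CI
Why: Williamson O-methylation of the acidic enolic 3-hydroxyl of a 3-hydroxy-4-pyranone.

Step 6
Reactants: 9 2-[2,4-bis(benzyloxy)-5-methoxyphenyl]-5-bromo-3-methoxy-4H-pyran-4-one; 10 di-tert-butyl squarate
Product: 12 rac-4-{6-[2,4-bis(benzyloxy)-5-methoxyphenyl]-5-methoxy-4-oxo-4H-pyran-3-yl}-2,3-di-tert-butoxy-4-hydroxycyclobut-2-en-1-one, via pyranon-3-ylmagnesium chloride 11 (not isolated)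
Conditions: i-PrMgCl·LiCl (1.05 equiv), THF, −40 °C; then into 10 (1.3 equiv), THF, −78 °C; aq. NH4Cl
Reagents that add atoms: none
Why: Bromine–magnesium exchange of an α-bromo-enone-type alkenyl bromide with the turbo-Grignard reagent should be fast at low temperature, where the cyclic β-oxygenated alkenylmagnesium species does not fragment, and its 1,2-addition (inverse addition, excess squarate) to either of the two equivalent carbonyl groups of the symmetrical squarate gives one racemic carbinol.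

Step 7
Reactants: 12 rac-4-{6-Ar-5-methoxy-4-oxo-4H-pyran-3-yl}-2,3-di-tert-butoxy-4-hydroxycyclobut-2-en-1-one
Product: 13 rac-4-{6-[2,4-bis(benzyloxy)-5-methoxyphenyl]-5-methoxy-4-oxo-4H-pyran-3-yl}-2,3-di-tert-butoxy-4-methoxycyclobut-2-en-1-one
Conditions: MeI, Ag2O, 4 Å MS, MeCN, rt, dark
Reagents that add atoms: iodomethane, CI
Why: Purdie methylation etherifies the tertiary carbinol under neutral conditions that leave the cyclobutenone and the pyranone carbonyl untouched.

Step 8
Reactants: 13 rac-4-{6-Ar-5-methoxy-4-oxo-4H-pyran-3-yl}-2,3-di-tert-butoxy-4-methoxycyclobut-2-en-1-one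
Product: 15 rac-4-{6-[2,4-bis(benzyloxy)-5-methoxyphenyl]-5-methoxy-4-oxo-4H-pyran-3-yl}-2-tert-butoxy-3,4-dimethoxycyclobut-2-en-1-one, via vinylogous acid 14 (not isolated)
Conditions: TFA (5 equiv), CH2Cl2, −10 °C, brief; evaporate cold; then TMSCHN2, PhMe–MeOH, 0 °C
Reagents that add atoms: (trimethylsilyl)diazomethane, C[Si](C)(C)C=[N+]=[N-]
Why: Acidolysis of a tert-butyl ester type should remove only the C3 tert-butyl group, because protonation of the cyclobutenone carbonyl turns it into a tert-butyl oxocarbenium ion that loses isobutene, whereas the C2 group is a mere enol ether and cold, short contact should keep the C4 methyl ether from ionising; diazoalkane O-methylation of vinylogous acid 14 then gives the same racemic product whichever oxygen reacts, because the two tautomers of 14 are mirror images, so tert-butoxy necessarily ends at C2 and methoxy at C3.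

Step 9
Reactants: 15 rac-4-{6-Ar-5-methoxy-4-oxo-4H-pyran-3-yl}-2-tert-butoxy-3,4-dimethoxycyclobut-2-en-1-one
Product: 18 2-[2,4-bis(benzyloxy)-5-methoxyphenyl]-7-tert-butoxy-8-hydroxy-3,5,6-trimethoxy-4H-chromen-4-one, via dienylketene 16 (not isolated), via 8aH-chromene-4,8-dione 17 (not isolated)
Conditions: PhMe (0.01 M, degassed), 110 °C, Ar
Reagents that add atoms: none
Why: Thermal conrotatory 4π ring opening of the cyclobutenone (cleavage of C1–C4) gives dienylketene 16, in which the donor 4-methoxy group has rotated outward and the pyranonyl group inward, next to the ketene carbon. Disrotatory 6π electrocyclisation then joins the ketene carbon to the pyranone CH next to the ring oxygen, closing the six-membered carbocyclic ring A through the C8–C8a bond to give dienone 17, whose C8a hydrogen shifts to oxygen to deliver the aromatic 8-phenol 18. The closest known reaction type is the thermal ring expansion of squarate-derived 4-aryl-, 4-heteroaryl- and 4-alkenyl-4-alkoxycyclobutenones to mono-protected hydroquinones, with the vinylogous-ester C=C of the 4-pyranone taking the place of the usual aryl or alkenyl 2π component. No stereocentre survives: the quaternary carbon of 15 becomes aromatic C5 and the transient C8a centre of 17 is lost on aromatisation. The step needs torquoselectivity, secured by the strong outward preference of an alkoxy donor at C4, and regioselective closure, secured because the pyranone carbon bearing the four-membered ring has only one ring neighbour with hydrogen (the other is the C4 carbonyl carbon); high dilution and exclusion of oxygen should keep the ketene from intermolecular capture and the electron-rich phenol from oxidation.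

Step 10
Reactants: 18 2-Ar-7-tert-butoxy-8-hydroxy-3,5,6-trimethoxy-4H-chromen-4-one
Product: 19 2-[2,4-bis(benzyloxy)-5-methoxyphenyl]-7-tert-butoxy-3,5,6,8-tetramethoxy-4H-chromen-4-one
Conditions: MeI, K2CO3, DMF, rt, Ar
Reagents that add atoms: iodomethane, CI
Why: Williamson methylation of the only free phenol in the molecule.

Step 11
Reactants: 19 2-Ar-7-tert-butoxy-3,5,6,8-tetramethoxy-4H-chromen-4-one
Product: 20 5,7-dihydroxy-2-(2,4-dihydroxy-5-methoxyphenyl)-3,6,8-trimethoxy-4H-chromen-4-one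
Conditions: BCl3 (8 equiv), C6HMe5 (6 equiv), CH2Cl2, −78 → 0 °C; MeOH
Reagents that add atoms: none
Why: Boron trichloride should cleave the tert-butyl ether and, with pentamethylbenzene as cation scavenger, both benzyl ethers at low temperature, and on warming to 0 °C should demethylate only the 5-methoxy group, which is peri to the C4 carbonyl and forms a six-membered boron chelate, leaving the 3-, 6-, 8- and 5'-methoxy groups.

Compound list
1 | 2,4,5-trimethoxybenzaldehyde | O=Cc1cc(OC)c(OC)cc1OC | starting material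
2 | 2,4-dihydroxy-5-methoxybenzaldehyde | O=Cc1cc(OC)c(O)cc1O | intermediate
3 | 2,4-bis(benzyloxy)-5-methoxybenzaldehyde | O=Cc1cc(OC)c(OCc2ccccc2)cc1OCc1ccccc1 | intermediate
4 | 3,4-dibromofuran | Brc1cocc1Br | starting material
5 | (3,4-dibromofuran-2-yl)lithium | [Li]c1occ(Br)c1Br | intermediate (not isolated)
6 | rac-[2,4-bis(benzyloxy)-5-methoxyphenyl](3,4-dibromofuran-2-yl)methanol | OC(c1occ(Br)c1Br)c1cc(OC)c(OCc2ccccc2)cc1OCc1ccccc1 | intermediate
7 | 2-[2,4-bis(benzyloxy)-5-methoxyphenyl]-4,5-dibromo-6-hydroxy-2H-pyran-3(6H)-one (diastereomer mixture) | OC1OC(c2cc(OC)c(OCc3ccccc3)cc2OCc2ccccc2)C(=O)C(Br)=C1Br | intermediate (not isolated)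
8 | 2-[2,4-bis(benzyloxy)-5-methoxyphenyl]-5-bromo-3-hydroxy-4H-pyran-4-one | O=c1c(Br)coc(-c2cc(OC)c(OCc3ccccc3)cc2OCc2ccccc2)c1O | intermediate
9 | 2-[2,4-bis(benzyloxy)-5-methoxyphenyl]-5-bromo-3-methoxy-4H-pyran-4-one | O=c1c(Br)coc(-c2cc(OC)c(OCc3ccccc3)cc2OCc2ccccc2)c1OC | intermediate
10 | di-tert-butyl squarate (3,4-di-tert-butoxycyclobut-3-ene-1,2-dione) | CC(C)(C)OC1=C(OC(C)(C)C)C(=O)C1=O | starting material
11 | {6-[2,4-bis(benzyloxy)-5-methoxyphenyl]-5-methoxy-4-oxo-4H-pyran-3-yl}magnesium chloride (LiCl complex) | Cl[Mg]c1coc(-c2cc(OC)c(OCc3ccccc3)cc2OCc2ccccc2)c(OC)c1=O | intermediate (not isolated)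
12 | rac-4-{6-[2,4-bis(benzyloxy)-5-methoxyphenyl]-5-methoxy-4-oxo-4H-pyran-3-yl}-2,3-di-tert-butoxy-4-hydroxycyclobut-2-en-1-one | OC1(c2coc(-c3cc(OC)c(OCc4ccccc4)cc3OCc3ccccc3)c(OC)c2=O)C(OC(C)(C)C)=C(OC(C)(C)C)C1=O | intermediate
13 | rac-4-{6-[2,4-bis(benzyloxy)-5-methoxyphenyl]-5-methoxy-4-oxo-4H-pyran-3-yl}-2,3-di-tert-butoxy-4-methoxycyclobut-2-en-1-one | COC1(c2coc(-c3cc(OC)c(OCc4ccccc4)cc3OCc3ccccc3)c(OC)c2=O)C(OC(C)(C)C)=C(OC(C)(C)C)C1=O | intermediate
14 | rac-4-{6-[2,4-bis(benzyloxy)-5-methoxyphenyl]-5-methoxy-4-oxo-4H-pyran-3-yl}-2-tert-butoxy-3-hydroxy-4-methoxycyclobut-2-en-1-one | COC1(c2coc(-c3cc(OC)c(OCc4ccccc4)cc3OCc3ccccc3)c(OC)c2=O)C(O)=C(OC(C)(C)C)C1=O | intermediate (not isolated)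
15 | rac-4-{6-[2,4-bis(benzyloxy)-5-methoxyphenyl]-5-methoxy-4-oxo-4H-pyran-3-yl}-2-tert-butoxy-3,4-dimethoxycyclobut-2-en-1-one | COC1(c2coc(-c3cc(OC)c(OCc4ccccc4)cc3OCc3ccccc3)c(OC)c2=O)C(OC)=C(OC(C)(C)C)C1=O | intermediate (key-step precursor)
16 | (3Z)-4-{6-[2,4-bis(benzyloxy)-5-methoxyphenyl]-5-methoxy-4-oxo-4H-pyran-3-yl}-2-tert-butoxy-3,4-dimethoxybuta-1,3-dien-1-one | O=C=C(OC(C)(C)C)/C(OC)=C(OC)\c1coc(-c2cc(OC)c(OCc3ccccc3)cc2OCc2ccccc2)c(OC)c1=O | intermediate (not isolated)
17 | rac-2-[2,4-bis(benzyloxy)-5-methoxyphenyl]-7-tert-butoxy-3,5,6-trimethoxy-8aH-chromene-4,8-dione | O=C1C(OC)=C(-c2cc(OC)c(OCc3ccccc3)cc2OCc2ccccc2)OC2C(=O)C(OC(C)(C)C)=C(OC)C(OC)=C12 | intermediate (not isolated)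
18 | 2-[2,4-bis(benzyloxy)-5-methoxyphenyl]-7-tert-butoxy-8-hydroxy-3,5,6-trimethoxy-4H-chromen-4-one | COc1cc(-c2oc3c(O)c(OC(C)(C)C)c(OC)c(OC)c3c(=O)c2OC)c(OCc2ccccc2)cc1OCc1ccccc1 | intermediate (key-step product)
19 | 2-[2,4-bis(benzyloxy)-5-methoxyphenyl]-7-tert-butoxy-3,5,6,8-tetramethoxy-4H-chromen-4-one | COc1cc(-c2oc3c(OC)c(OC(C)(C)C)c(OC)c(OC)c3c(=O)c2OC)c(OCc2ccccc2)cc1OCc1ccccc1 | intermediate
20 | 5,7-dihydroxy-2-(2,4-dihydroxy-5-methoxyphenyl)-3,6,8-trimethoxy-4H-chromen-4-one (5,7,2',4'-tetrahydroxy-3,6,8,5'-tetramethoxyflavone) | COc1cc(-c2oc3c(OC)c(O)c(OC)c(O)c3c(=O)c2OC)c(O)cc1O | target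

Total step count: 11. Longest linear sequence: 11 steps (1 → 20); 4 and 10 are purchased and enter at steps 3 and 6.

Steps most likely to fail: step 9, step 6, step 8.

The first risk is step 9, the ring expansion. The ketene carbon has to bond to the pyranone carbon next to the ring oxygen, the electron-poor end of the vinylogous ester, so the 6π closure may be slow. The ketene could then be captured by phenol already formed, and forcing temperatures would endanger the tert-butyl enol ether. The fallback turns the pyranone around: the ketene closes onto the nucleophilic carbon next to the pyranone carbonyl group, and ring A forms through C4a–C5 with 5-OH and 8-OMe already in place.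
- It sets out from Grignard reagent 11. Quenching with aq. NH4Cl gives 2-Ar-3-methoxy-4H-pyran-4-one F1 as the halogen-free pyranone.
- TMPMgCl·LiCl (THF, −40 °C) should remove the most acidic proton, next to the ring oxygen, to give {6-Ar-5-methoxy-4-oxo-4H-pyran-2-yl}magnesium chloride F2, an α-oxygenated alkenylmagnesium species that has no β-leaving group.
- Addition to purchased dimethyl squarate gives rac-4-{6-Ar-5-methoxy-4-oxo-4H-pyran-2-yl}-4-hydroxy-2,3-dimethoxycyclobut-2-en-1-one F3 as the carbinol.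
- MeI/Ag2O gives rac-4-{6-Ar-5-methoxy-4-oxo-4H-pyran-2-yl}-2,3,4-trimethoxycyclobut-2-en-1-one F4 as its methyl ether.
- LiI (EtOAc, 50 °C) should remove only the vinylogous-ester methyl group by SN2 attack to give the vinylogous acid rac-4-{6-Ar-5-methoxy-4-oxo-4H-pyran-2-yl}-3-hydroxy-2,4-dimethoxycyclobut-2-en-1-one F5, whose two tautomers are again mirror images.
- O-Benzylation (BnBr, Ag2O) therefore gives a single constitution, rac-3-(benzyloxy)-4-{6-Ar-5-methoxy-4-oxo-4H-pyran-2-yl}-2,4-dimethoxycyclobut-2-en-1-one F6, whichever oxygen reacts.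
- Thermolysis (PhMe, 110 °C, Ar) should give 2-Ar-7-(benzyloxy)-5-hydroxy-3,6,8-trimethoxy-4H-chromen-4-one F7 with the chelated 5-hydroxyl free.
- BCl3/pentamethylbenzene at −78 °C, which now only has to remove three benzyl groups, comes back to the route at target 20.

The second risk is step 6, the metalation and addition. The magnesiated pyranone may fragment by β-elimination of the ring oxygen, or the exchange reagent may add to the pyranone before the bromine–magnesium exchange is complete. The fallback replaces exchange by oxidative insertion. It sets out from 9: zinc dust activated with LiCl (THF, 25–40 °C) should insert into the activated C–Br bond to give {6-Ar-5-methoxy-4-oxo-4H-pyran-3-yl}zinc bromide F8, a more covalent reagent that does not fragment. Its MgCl2-promoted 1,2-addition to squarate 10 (THF, 0 °C → rt) comes back to the route at 12.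

The third risk is step 8, the exchange of tert-butyl for methyl. Acid may also ionise the C4 methyl ether, which is a vinylogous ketal, and drain the material into a 4-hydroxycyclobutene-1,2-dione, or it may remove the second tert-butyl group as well. The fallback postpones the distinction between O6 and O7 until after the ring expansion, where it rests on phenol acidity.
- It sets out from 13. Thermolysis under the key-step conditions (PhMe, 110 °C, Ar) should give 2-Ar-6,7-di-tert-butoxy-8-hydroxy-3,5-dimethoxy-4H-chromen-4-one F9 as the phenol.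
- MeI/K2CO3 gives 2-Ar-6,7-di-tert-butoxy-3,5,8-trimethoxy-4H-chromen-4-one F10 as its methyl ether.
- TFA (CH2Cl2, rt) removes both tert-butyl groups to give the catechol 2-Ar-6,7-dihydroxy-3,5,8-trimethoxy-4H-chromen-4-one F11, in which the 7-hydroxyl, conjugated with the C4 carbonyl group through ring A, is the more acidic.
- BnBr (1 equiv)/K2CO3 in acetone under argon should therefore give 2-Ar-7-(benzyloxy)-6-hydroxy-3,5,8-trimethoxy-4H-chromen-4-one F12 selectively.
- MeI/K2CO3 gives 2-Ar-7-(benzyloxy)-3,5,6,8-tetramethoxy-4H-chromen-4-one F13 as the fully protected flavone.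
- BCl3/pentamethylbenzene (−78 → 0 °C), which removes three benzyl groups and the chelated 5-methyl group, comes back to the route at target 20.

Further compounds
F1 | step 9 | 2-[2,4-bis(benzyloxy)-5-methoxyphenyl]-3-methoxy-4H-pyran-4-one | O=c1ccoc(-c2cc(OC)c(OCc3ccccc3)cc2OCc2ccccc2)c1OC
F2 | step 9 | {6-[2,4-bis(benzyloxy)-5-methoxyphenyl]-5-methoxy-4-oxo-4H-pyran-2-yl}magnesium chloride | Cl[Mg]c1cc(=O)c(OC)c(-c2cc(OC)c(OCc3ccccc3)cc2OCc2ccccc2)o1
F3 | step 9 | rac-4-{6-[2,4-bis(benzyloxy)-5-methoxyphenyl]-5-methoxy-4-oxo-4H-pyran-2-yl}-4-hydroxy-2,3-dimethoxycyclobut-2-en-1-one | OC1(c2cc(=O)c(OC)c(-c3cc(OC)c(OCc4ccccc4)cc3OCc3ccccc3)o2)C(OC)=C(OC)C1=O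
F4 | step 9 | rac-4-{6-[2,4-bis(benzyloxy)-5-methoxyphenyl]-5-methoxy-4-oxo-4H-pyran-2-yl}-2,3,4-trimethoxycyclobut-2-en-1-one | COC1(c2cc(=O)c(OC)c(-c3cc(OC)c(OCc4ccccc4)cc3OCc3ccccc3)o2)C(OC)=C(OC)C1=O
F5 | step 9 | rac-4-{6-[2,4-bis(benzyloxy)-5-methoxyphenyl]-5-methoxy-4-oxo-4H-pyran-2-yl}-3-hydroxy-2,4-dimethoxycyclobut-2-en-1-one | COC1(c2cc(=O)c(OC)c(-c3cc(OC)c(OCc4ccccc4)cc3OCc3ccccc3)o2)C(O)=C(OC)C1=O
F6 | step 9 | rac-3-(benzyloxy)-4-{6-[2,4-bis(benzyloxy)-5-methoxyphenyl]-5-methoxy-4-oxo-4H-pyran-2-yl}-2,4-dimethoxycyclobut-2-en-1-one | COC1(c2cc(=O)c(OC)c(-c3cc(OC)c(OCc4ccccc4)cc3OCc3ccccc3)o2)C(OCc2ccccc2)=C(OC)C1=O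
F7 | step 9 | 7-(benzyloxy)-2-[2,4-bis(benzyloxy)-5-methoxyphenyl]-5-hydroxy-3,6,8-trimethoxy-4H-chromen-4-one | COc1cc(-c2oc3c(OC)c(OCc4ccccc4)c(OC)c(O)c3c(=O)c2OC)c(OCc2ccccc2)cc1OCc1ccccc1
F8 | step 6 | {6-[2,4-bis(benzyloxy)-5-methoxyphenyl]-5-methoxy-4-oxo-4H-pyran-3-yl}zinc bromide | Br[Zn]c1coc(-c2cc(OC)c(OCc3ccccc3)cc2OCc2ccccc2)c(OC)c1=O
F9 | step 8 | 2-[2,4-bis(benzyloxy)-5-methoxyphenyl]-6,7-di-tert-butoxy-8-hydroxy-3,5-dimethoxy-4H-chromen-4-one | COc1cc(-c2oc3c(O)c(OC(C)(C)C)c(OC(C)(C)C)c(OC)c3c(=O)c2OC)c(OCc2ccccc2)cc1OCc1ccccc1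
F10 | step 8 | 2-[2,4-bis(benzyloxy)-5-methoxyphenyl]-6,7-di-tert-butoxy-3,5,8-trimethoxy-4H-chromen-4-one | COc1cc(-c2oc3c(OC)c(OC(C)(C)C)c(OC(C)(C)C)c(OC)c3c(=O)c2OC)c(OCc2ccccc2)cc1OCc1ccccc1
F11 | step 8 | 2-[2,4-bis(benzyloxy)-5-methoxyphenyl]-6,7-dihydroxy-3,5,8-trimethoxy-4H-chromen-4-one | COc1cc(-c2oc3c(OC)c(O)c(O)c(OC)c3c(=O)c2OC)c(OCc2ccccc2)cc1OCc1ccccc1
F12 | step 8 | 7-(benzyloxy)-2-[2,4-bis(benzyloxy)-5-methoxyphenyl]-6-hydroxy-3,5,8-trimethoxy-4H-chromen-4-one | COc1cc(-c2oc3c(OC)c(OCc4ccccc4)c(O)c(OC)c3c(=O)c2OC)c(OCc2ccccc2)cc1OCc1ccccc1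
F13 | step 8 | 7-(benzyloxy)-2-[2,4-bis(benzyloxy)-5-methoxyphenyl]-3,5,6,8-tetramethoxy-4H-chromen-4-one | COc1cc(-c2oc3c(OC)c(OCc4ccccc4)c(OC)c(OC)c3c(=O)c2OC)c(OCc2ccccc2)cc1OCc1ccccc1
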